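All constants belong to no real substance; no experiment stands behind them.

I started at late times, where G goes over to X, and reckoned with the fraction of G left rather than with the X made.

| setting | spring | noon | autumn | winter |
|---|---|---|---|---|
| Z | 24 mM | 24 mM (fed, over 6.0 h) | 24 mM | 24 mM (fed, over 6.0 h) |
| D | 22.8 mM (in portions, 3, over 6.0 h) | 22.8 mM | 22.8 mM (fed, over 6.0 h) | 22.8 mM |
| E | 7.20 mM | 7.20 mM | 7.20 mM | 7.20 mM |
| temperature | 60 °C | 60 °C | 60 °C |  |
| time | 15 h | 15 h | 15 h | 15 h |
| remark | first portion at the start, last at 6.0 h | all else is in the flask from the start; the feed brings no volume worth counting | all else is in the flask from the start; the feed brings no volume worth counting | the addition at 30 °C, then warmed to 60 °C; the feed brings no volume worth counting |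

    Z + D + L → G + 2 L (k1 = 51 M⁻² min⁻¹, Ea1 = 51.0 kJ mol⁻¹)
    Z + D → G + L (k2 = 6.5 × 10⁻⁵ M⁻¹ min⁻¹, Ea2 = 101 kJ mol⁻¹)
    Z + E → Z.E (k3 = 0.26 M⁻¹ min⁻¹, Ea3 = 64.0 kJ mol⁻¹)
    G → X (k4 = 0.0029 min⁻¹, Ea4 = 119 kJ mol⁻¹)
    (constants at 60 °C)

* which flask leads in amount of X, in percent of the Z charged ("all alike" within 1.5 percentage points) (spring / noon / autumn / winter / all alike)
* how much X is there at the end, in percent of the Z charged: spring
* how much X is there at the end, in percent of the Z charged: noon
* how much X is there at the end, in percent of the Z charged: autumn
* how much X is there at the end, in percent of the Z charged: winter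

- constants are those at 60 °C; use the activation energies for any other temperature

1. E can hold 7.20 mM of Z, and the remaining 16.8 mM needs less D than the 22.8 mM charged, so Z is the limiting reagent. If E took its whole charge of Z, 70.0 % of the Z would be left for G and then X.
2. The clock on that last step is the half-life of G, 3.98 h, the time in which G falls to half by G → X. If G had stood from the start, 7.34 % of it would be left at 15 h.
3. But G does not stand from the start. The plain step has a pseudo-first-order half-life for Z of 7800 h, far longer than the run, so G must wait for autocatalysis.
4. The plain step seeds L at a level of 0.00127 mM, and I needed L near 8.40 mM, half the possible G. That takes 8.79 e-foldings.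
5. My objection was that E takes Z meanwhile: its half-life for Z is 6.17 h, shorter than the run. So I took the growth rate with Z less E, 0.0195 min⁻¹, and half of it during the feed.
6. In noon the feed gave 3.52 e-foldings, and the rest put ignition at 10.5 h. G then had 4.50 h, so 45.7 % of it was left and X came to 38.0 %.
7. Spring and autumn got the same clock, so I started them from the figure of noon. I expected them a little lower, since the Z added by the feed averages 12.0 mM over the feed in noon, less than the 24 mM present from the start in spring and autumn, and E's step goes with [Z].
8. In winter, the autocatalytic step runs 0.162 times as fast in the cold, and the seed level falls to 2.14 × 10⁻⁴ mM, lower than the level at 60 °C. I counted the feed as lost, so I put ignition at 13.5 h and X at 16.1 %.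

The forecast said 42 % for spring, 46 % for noon, 42 % for autumn and 28 % for winter, with noon leading, on the ground that “X depends mainly on how much of the 15 h remains”.

The simulation gave X as 31.2 % in spring, 34.0 % in noon, 30.7 % in autumn and 16.7 % in winter, so noon leads. In noon at 10.4 h, Z had a half-life of 1.9 h by the autocatalytic step, shorter than the 4.0 h of G by G → X. At the end of noon G stood at 31.9 % beside X at 34.0 %, which through 3.98 h reads as a single age of 4.17 h against my 4.50 h.

In the neighbour flask, noon run at 85 °C, the half-life of G shortens to 11.9 min, so the hours after the feed hold 45.3 half-lives. The computed end has G at 0 % and X at 71.5 %.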